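**Assumptions:** The target has no stereocentres, only five E-trisubstituted alkenes. Compounds 1, 5, 17 and 19 (isoprene monoxide, prenyl bromide, squaric acid, propyne) are taken as commercial, each with ≤8 non-hydrogen atoms. The E-alkene geometry is set once, in compound 2, and carried through by stereoretentive couplings.

## Retrosynthesis
- The ring–side-chain bond (C6–CH2) is disconnected as a radical-pair coupling: a photo-generated all-E hexaprenyl radical from an allylstannane meets the only C–H of a protected 3-demethyl-CoQ0-type quinone.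
- The all-E hexaprenyl stannane is built by five head-to-tail Pd-catalysed allyl–allyl (Stille-type) couplings of one isoprene-derived C5 stannane/dihalide pair plus prenyl stannane.
- The single ring, the quinone, is made first, before any coupling. It comes from squaric acid by 4-alkynylcyclobutenone ring expansion (a thermal diradical process), with the future 3-OH carried as an isopropyl ether that is removed last.

## Forward synthesis

**Step 1**
Reactants: 1 (isoprene monoxide)
Product: 2 ((2E)-4-chloro-2-methylbut-2-en-1-ol)
Conditions: conc. HCl (1 equiv), CuCl (cat.), 0 °C; isolate the E isomer by distillation or chromatography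
Reagents that add atoms: HCl (Cl)
Why: Acid-mediated 1,4-opening of the vinyl epoxide puts Cl on the vinyl terminus and leaves CH2OH on the methyl-bearing carbon. This sets the E geometry used throughout.

**Step 2**
Reactants: 2
Product: 3 ((2E)-1-bromo-4-chloro-2-methylbut-2-ene)
Conditions: PPh3, CBr4, CH2Cl2, 0 °C
Reagents that add atoms: CBr4 (BrC(Br)(Br)Br)
Why: The Appel reaction converts the primary allylic alcohol by SN2 with no change in alkene geometry. The allylic chloride survives and is much less reactive toward Pd(0) than the bromide.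

**Step 3**
Reactants: 2
Product: 4 ((2E)-2-methyl-4-(tributylstannyl)but-2-en-1-ol)
Conditions: Bu3SnLi (2.2 equiv, from Bu3SnH + LDA), THF, –78 → 0 °C
Reagents that add atoms: Bu3SnLi ([Li][Sn](CCCC)(CCCC)CCCC)
Why: The first equivalent deprotonates the OH. The second displaces the primary allylic chloride by SN2 with retention of E geometry. The free alcohol serves as an unreactive "protected" electrophile later.

**Step 4**
Reactants: 5 (prenyl bromide)
Product: 6 (prenyltributylstannane)
Conditions: Bu3SnLi, THF, –78 °C
Reagents that add atoms: Bu3SnLi ([Li][Sn](CCCC)(CCCC)CCCC)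
Why: SN2 at the primary allylic bromide gives the linear (α) stannane.

**Step 5**
Reactants: 3, 4
Product: 7 ((2E,6E)-8-chloro-2,6-dimethylocta-2,6-dien-1-ol)
Conditions: Pd(PPh3)4 (5 mol %), THF, 0 → 25 °C
Reagents that add atoms: none
Why: Proposed new method: Stille-type allyl–allyl coupling on trisubstituted polyprenyl units. The allylic bromide is selectively ionised, and bis(π-allyl)Pd reductive elimination joins the two unhindered CH2 termini (head-to-tail), giving a linear bond with E geometry kept. The closest known reaction is Pd-catalysed coupling of allylic halides with allylstannanes to give 1,5-dienes.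

**Step 6**
Reactants: 7
Product: 8 ((2E,6E)-1-bromo-8-chloro-2,6-dimethylocta-2,6-diene)
Conditions: PPh3, CBr4, CH2Cl2, 0 °C
Reagents that add atoms: CBr4 (BrC(Br)(Br)Br)
Why: Appel bromination as in Step 2 re-creates the electrophilic terminus.

**Step 7**
Reactants: 8, 4
Product: 9 ((2E,6E,10E)-12-chloro-2,6,10-trimethyldodeca-2,6,10-trien-1-ol)
Conditions: Pd(PPh3)4 (5 mol %), THF, 0 → 25 °C
Reagents that add atoms: none
Why: Same allyl–allyl coupling as Step 5, extending the chain by one isoprene unit.

**Step 8**
Reactants: 9
Product: 10 (corresponding C15 allylic bromide)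
Conditions: PPh3, CBr4, CH2Cl2, 0 °C
Reagents that add atoms: CBr4 (BrC(Br)(Br)Br)
Why: Appel bromination as in Step 2.

**Step 9**
Reactants: 10, 4
Product: 11 ((2E,6E,10E,14E)-16-chloro-2,6,10,14-tetramethylhexadeca-2,6,10,14-tetraen-1-ol)
Conditions: Pd(PPh3)4 (5 mol %), THF, 0 → 25 °C
Reagents that add atoms: none
Why: Same allyl–allyl coupling as Step 5.

**Step 10**
Reactants: 11
Product: 12 (C20 allylic bromide)
Conditions: PPh3, CBr4, CH2Cl2, 0 °C
Reagents that add atoms: CBr4 (BrC(Br)(Br)Br)
Why: Appel bromination as in Step 2.

**Step 11**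
Reactants: 12, 4
Product: 13 ((2E,6E,10E,14E,18E)-20-chloro-2,6,10,14,18-pentamethylicosa-2,6,10,14,18-pentaen-1-ol)
Conditions: Pd(PPh3)4 (5 mol %), THF, 0 → 25 °C
Reagents that add atoms: none
Why: Same allyl–allyl coupling as Step 5.

**Step 12**
Reactants: 13
Product: 14 (C25 allylic bromide)
Conditions: PPh3, CBr4, CH2Cl2, 0 °C
Reagents that add atoms: CBr4 (BrC(Br)(Br)Br)
Why: Appel bromination as in Step 2.

**Step 13**
Reactants: 14, 6
Product: 15 ((2E,6E,10E,14E,18E)-1-chloro-3,7,11,15,19,23-hexamethyltetracosa-2,6,10,14,18,22-hexaene, i.e. hexaprenyl chloride)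
Conditions: Pd(PPh3)4 (5 mol %), THF, 0 → 25 °C
Reagents that add atoms: none
Why: The last coupling installs the terminal Me2C=CH– unit. Bis(π-allyl)Pd elimination bonds through the prenyl CH2 terminus, not the CMe2 terminus, so there is no reverse-prenyl product.

**Step 14**
Reactants: 15
Product: 16 (all-E hexaprenyltributylstannane)
Conditions: Bu3SnLi, THF, –78 °C
Reagents that add atoms: Bu3SnLi ([Li][Sn](CCCC)(CCCC)CCCC)
Why: SN2 at the primary allylic chloride gives the α-stannane with the E geometry retained. This is the radical precursor.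

**Step 15**
Reactants: 17 (squaric acid)
Product: 18 (diisopropyl squarate)
Conditions: iPrOH, benzene, reflux, Dean–Stark
Reagents that add atoms: iPrOH (CC(C)O)
Why: Acid-catalysed esterification. The isopropyl group on the α-carbon is later converted to the free OH.

**Step 16**
Reactants: 18, 19 (propyne)
Product: 20 (4-hydroxy-2,3-diisopropoxy-4-(prop-1-yn-1-yl)cyclobut-2-en-1-one)
Conditions: propyne + n-BuLi, THF, –78 °C; add 18; then TFAA, aqueous workup
Reagents that add atoms: none
Why: The lithium acetylide adds 1,2 to a squarate carbonyl (Liebeskind–Moore entry). The alkyne supplies the ring CH3 and the carbon that becomes the ring C–H.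

**Step 17**
Reactants: 20
Product: 21 (4-hydroxy-2-isopropoxy-3-methoxy-4-(prop-1-yn-1-yl)cyclobut-2-en-1-one)
Conditions: MeOH, TsOH (cat.), 25 °C
Reagents that add atoms: MeOH (CO)
Why: Only the β-alkoxy group of the vinylogous ester (C3) undergoes addition–elimination exchange. The α-isopropoxy enol ether is inert. This places OMe and O-iPr regiospecifically.

**Step 18**
Reactants: 21
Product: 22 (2-isopropoxy-3-methoxy-5-methyl-1,4-benzoquinone)
Conditions: p-xylene, 1,4-cyclohexadiene (5 equiv), 140 °C, sealed tube; then Ag2O, CH2Cl2, 25 °C (one pot)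
Reagents that add atoms: none
Why: Moore–Liebeskind rearrangement. 4π ring opening gives a vinylketene, then 6-ring radical cyclisation onto the alkyne gives an aryl/phenoxyl diradical. The aryl radical takes H from cyclohexadiene, and Ag2O oxidises the hydroquinone to 22. The ring-closure bond is ketene carbon to the Me-bearing alkyne carbon, which puts Me next to the carbonyl that is flanked by C–O-iPr. One C–H remains.

**Step 19**
Reactants: 22, 16
Product: 23 (2-isopropoxy-3-methoxy-5-methyl-6-[(2E,6E,10E,14E,18E)-hexaprenyl]-1,4-benzoquinone)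
Conditions: 22 (3 equiv), 16 (1 equiv), MeCN/CH2Cl2 (1:1, degassed), blue LEDs (450 nm), 25 °C, 12 h; then Ag2O, 25 °C; KF/silica workup to remove tin
Reagents that add atoms: none
Why: Proposed new method: this is the key radical step. Excited quinone oxidises the allylstannane (E_ox ≈ 1.2 V, versus ≈ 2 V for the chain alkenes). The radical cation loses Bu3Sn⁺ to give an all-E hexaprenyl radical plus the quinone radical anion. The pair couples in cage, through the primary allyl terminus, at the only ring C–H (C6). The E geometry survives because allyl-radical rotation (≈15 kcal/mol) is slower than coupling. Tautomerisation gives the hydroquinone, and Ag2O reoxidises it to 23. The closest known reactions are photoinduced electron-transfer allylation of quinones by allylstannanes and Fieser/Kochi radical alkylation of quinones.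

**Step 20**
Reactants: 23
Product: 24 (3-demethylubiquinone-6, the target)
Conditions: BCl3, CH2Cl2, –78 °C, 10 min; quench with MeOH/aqueous NaHCO3
Reagents that add atoms: none
Why: Lewis-acid chelation at the quinone C=O cleaves the secondary isopropyl ether (SN1-like, loss of iPrCl) much faster than the methyl ether. This unmasks the hydroxyl on the carbon next to the carbonyl flanked by CH3, matching the target SMILES.

## Checks against the target
- Ring: 6-membered quinone with OMe and OH adjacent. The OH carbon sits next to the C=O that bears the neighbouring C–CH3, and the OMe carbon sits next to the C=O that bears the neighbouring C–hexaprenyl, exactly as in COC1=C(O)C(=O)C(C)=C(R)C1=O.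
- Side chain: six isoprene units, five E-CH=C(CH3) alkenes plus the terminal CH=C(CH3)2, all-E as in the target SMILES.
- Atom accounting: each coupling loses only Br/Sn; Step 18 is an isomerisation plus 2H in and 2H out; Step 19 loses Bu3Sn and the ring H.
- Functional-group survival: the alkenes survive Appel, Pd and organotin conditions; Steps 19 and 20 are the exposed ones (see risks below).
- Stereochemistry: only alkene geometry exists, set in 2 and never scrambled, since all bond-forming steps are stereoretentive.

## Compound list
1 | isoprene monoxide (2-methyl-2-vinyloxirane) | C=CC1(C)CO1 | starting material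
2 | (2E)-4-chloro-2-methylbut-2-en-1-ol | ClC/C=C(\C)CO | intermediate
3 | (2E)-1-bromo-4-chloro-2-methylbut-2-ene | ClC/C=C(\C)CBr | intermediate
4 | (2E)-2-methyl-4-(tributylstannyl)but-2-en-1-ol | CCCC[Sn](CCCC)(CCCC)C/C=C(\C)CO | intermediate
5 | prenyl bromide | CC(C)=CCBr | starting material
6 | prenyltributylstannane | CCCC[Sn](CCCC)(CCCC)CC=C(C)C | intermediate
7 | (2E,6E)-8-chloro-2,6-dimethylocta-2,6-dien-1-ol | ClC/C=C(\C)CC/C=C(\C)CO | intermediate
8 | (2E,6E)-1-bromo-8-chloro-2,6-dimethylocta-2,6-diene | ClC/C=C(\C)CC/C=C(\C)CBr | intermediate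
9 | (2E,6E,10E)-12-chloro-2,6,10-trimethyldodeca-2,6,10-trien-1-ol | ClC/C=C(\C)CC/C=C(\C)CC/C=C(\C)CO | intermediate
10 | corresponding C15 allylic bromide | ClC/C=C(\C)CC/C=C(\C)CC/C=C(\C)CBr | intermediate
11 | (2E,6E,10E,14E)-16-chloro-2,6,10,14-tetramethylhexadeca-2,6,10,14-tetraen-1-ol | ClC/C=C(\C)CC/C=C(\C)CC/C=C(\C)CC/C=C(\C)CO | intermediate
12 | corresponding C20 allylic bromide | ClC/C=C(\C)CC/C=C(\C)CC/C=C(\C)CC/C=C(\C)CBr | intermediate
13 | (2E,6E,10E,14E,18E)-20-chloro-2,6,10,14,18-pentamethylicosa-2,6,10,14,18-pentaen-1-ol | ClC/C=C(\C)CC/C=C(\C)CC/C=C(\C)CC/C=C(\C)CC/C=C(\C)CO | intermediate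
14 | corresponding C25 allylic bromide | ClC/C=C(\C)CC/C=C(\C)CC/C=C(\C)CC/C=C(\C)CC/C=C(\C)CBr | intermediate
15 | all-E hexaprenyl chloride | ClC/C=C(\C)CC/C=C(\C)CC/C=C(\C)CC/C=C(\C)CC/C=C(\C)CCC=C(C)C | intermediate
16 | all-E hexaprenyltributylstannane | CCCC[Sn](CCCC)(CCCC)C/C=C(\C)CC/C=C(\C)CC/C=C(\C)CC/C=C(\C)CC/C=C(\C)CCC=C(C)C | intermediate
17 | squaric acid | O=C1C(=O)C(O)=C1O | starting material
18 | diisopropyl squarate | CC(C)OC1=C(OC(C)C)C(=O)C1=O | intermediate
19 | propyne | CC#C | starting material
20 | 4-hydroxy-2,3-diisopropoxy-4-(prop-1-yn-1-yl)cyclobut-2-en-1-one | CC#CC1(O)C(=O)C(OC(C)C)=C1OC(C)C | intermediate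
21 | 4-hydroxy-2-isopropoxy-3-methoxy-4-(prop-1-yn-1-yl)cyclobut-2-en-1-one | CC#CC1(O)C(=O)C(OC(C)C)=C1OC | intermediate
22 | 2-isopropoxy-3-methoxy-5-methyl-1,4-benzoquinone | CC(C)OC1=C(OC)C(=O)C=C(C)C1=O | intermediate
23 | 2-isopropoxy-3-methoxy-5-methyl-6-hexaprenyl-1,4-benzoquinone | CC(C)OC1=C(OC)C(=O)C(C/C=C(\C)CC/C=C(\C)CC/C=C(\C)CC/C=C(\C)CC/C=C(\C)CCC=C(C)C)=C(C)C1=O | intermediate
24 | 3-demethylubiquinone-6 | COC1=C(O)C(=O)C(C)=C(C/C=C(\C)CC/C=C(\C)CC/C=C(\C)CC/C=C(\C)CC/C=C(\C)CCC=C(C)C)C1=O | target

## Totals
Total steps: 20. Longest linear sequence: 14 (1 → 2 → 3 → 7 → 8 → 9 → 10 → 11 → 12 → 13 → 14 → 15 → 16 → 23 → 24, i.e. Steps 1, 2, 5–14, 19, 20). The ring arm, Steps 15–18, joins at Step 19.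

## Three steps most likely to fail
1. **Step 19 (photo-radical coupling).** The excited quinone may instead undergo [2+2] photocycloaddition with the chain alkenes, reduction, or O-coupling.
   Fallback: a non-radical route, Lewis-acid (BF3·OEt2, CH2Cl2, –78 °C) Sakurai-type allylation of 22 with stannane 16, then Ag2O oxidation (Naruta-type).
2. **Steps 5–13 (five Pd allyl–allyl couplings).** Cumulative risks are E/Z erosion, α/γ regiochemistry, and loss of the ring-end allylic chloride to Pd or stannane.
   Fallback: build the chain by Biellmann sulfone alkylation of allylic sulfones with the ring end protected as a silyl ether, followed by Pd/LiBEt3H desulfonylation, in place of the organostannane couplings.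
3. **Step 20 (BCl3 de-isopropylation).** The hexaprenyl polyene or the methyl ether may be damaged, or the wrong ether cleaved.
   Fallback: redesign the ring with diallyl squarate in place of 18 so the OH is carried as an allyl ether, and remove it at the end with Pd(PPh3)4/morpholine under neutral conditions.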